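## The problem

The target has no stereocentre; it is a problem of ring construction and of oxygen placement on four benzene rings. A dibenzofuran (ring A with hydroxyls at C7 and C9, ring B) carries a hydroxyl at C3, and its C1 and C2 oxygens close a 1,4-dioxin onto ring D; ring D is pentaoxygenated and carries the 3,5-dihydroxyphenoxy group (ring E). Ring B is substituted at every carbon but C4, and ring D at every carbon but one, so all aryl–oxygen bonds are made at crowded positions. The dioxin joins two unsymmetrical rings: the C1 oxygen must sit on the ring D carbon next to the hydroxyl flanked by C–H, and the C2 oxygen on the carbon next to the ring E ether. Syntheses of dioxins from a catechol and an activated arene lose this orientation through Smiles rearrangement, so the orientation has to be locked by the order of events. The seven free phenols on electron-rich rings are prone to air oxidation and must stay masked to the last step. The dearomatized intermediates (quinone monoketal, para-quinol) tolerate only mild acid. The feature that opens the route lies in ring B: the lone hydroxyl at C3 is para to the biaryl carbon C9b, and the furan oxygen sits on C4a, ortho to C9b. With C3 as carbonyl, C9b as carbinol carbon and C4a as β-carbon, this is a 4-aryl-4-hydroxycyclohexa-2,5-dienone carrying an ortho-phenol on the aryl group.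

## Retrosynthesis

**Unmasking (26 from 25).** The seven O–methyl bonds of 25 are cut last. Methyl ethers are the only masks that survive aryllithium, peracid, BCl3 and hot copper/base alike. The forward reaction must cleave seven methyl ethers without touching the diaryl ethers, the dioxin or the furan.

**Second dioxin bond (25 from 24).** The bond between the C2 oxygen and the bromine-bearing carbon of ring D is cut. Closing it by copper catalysis on a ring D that carries only donors is preferred to an SNAr closure on an activated ring D. In the activated ring the free C2 phenoxide would attack the ipso carbon of the first ether bond and move ring D from one oxygen to the other before closure. In 24 the only reachable electrophilic carbon is the bromide, so the orientation set earlier cannot change.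

**Ring D oxygens and the C2 phenol (24 from 23, 22 and 20).** The C2 benzyl ether is removed only after ring D has been made electron-rich. The two ring D methoxy groups come from phenols, and these from the two formyl groups of 20 by Baeyer–Villiger oxidation. The formyl groups serve twice: they activate ring D for both ether-forming substitutions, and they mark the two carbons that must end as C–OH.

**First dioxin bond and the ring E ether (20 from 14 and 19; 19 from 17 and 18; 17 from 16 and 15).** The C1 oxygen–ring D bond and the ring E oxygen–ring D bond are both cut as SNAr displacements of fluoride. Dialdehyde 17 is symmetric: each fluorine is ortho to one formyl group and para to the other, and the bromine sits between them. The first phenol (18) can therefore enter at either fluorine with the same result, and the second (14) has a single fluorine left. Against a one-pot reaction of a free catechol with a difluoride, this costs protecting-group steps but fixes which oxygen is bonded to which carbon. Compound 17 comes from commercial 15 by formylation of the C–Br bond and bromination between the fluorines.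

**Differentiating the catechol (14 from 13 and 12).** Only the C1 hydroxyl may be free when 19 is attached. The C1 oxygen therefore carries an allyl group, removed by Pd(PPh3)4 in the presence of the C2 benzyl ether. The three phenols of 12 are methylated beforehand.

**Key disconnection (12 from 10 by way of 11).** The furan C–O bond from the ring A oxygen to C4a is cut and ring B is dearomatized to a para-quinol; the C3 hydroxyl becomes a ketone masked as a dimethyl ketal. The precursor 10 has no furan and no aromatic ring B, yet already holds all four ring B oxygens in place. The forward reaction must unmask ketone and phenol, add the phenol to the C–H β-carbon and not to the allyloxy-bearing one, and aromatize before an aryl shift can occur.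

**Biaryl bond (10 from 6 and 9; 9 from 8; 8 from 7).** The C9a–C9b bond is cut to quinone monoketal 6 and aryllithium 9. Ring A is carried as the threefold symmetric tris(methoxymethyl) ether 8: ortho-lithiation has only one possible site, and either ortho-oxygen leads to the same dibenzofuran.

**Quinone monoketal (6 from 5, 3, 2 and 1).** The ketal comes from a para-methoxyphenol by oxidation with PhI(OAc)2 in methanol, and the phenol from an aldehyde by Baeyer–Villiger oxidation. In commercial 1 the two catechol hydroxyls differ strongly, since one is hydrogen-bonded and conjugated to the formyl group. Benzyl can therefore be placed on the oxygen that becomes the C2 oxygen and allyl on the one that becomes the C1 oxygen. The aldehyde carbon marks the carbon that will receive ring A.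

## Roads not taken

**Alternative 1:** Ring D is built from a squarate ester. Cyclobutenone A2 opens on heating to a dienylketene, which closes and tautomerizes to phenol A1. The merit is real: a pentaoxygenated benzene with five differently masked oxygens arrives in very few steps, and its substitution pattern is fixed by the cyclobutenone. For ring D alone this is better than the chosen plan, where the ring D oxygens are finished only in steps 14 and 15. The weak points lie outside ring D. In A1 the two adjacent isopropoxy oxygens are the future dioxin oxygens, so ring B would have to offer electrophilic carbons at C1 and C2 of a dibenzofuran, one of them in the bay. Those two oxygens are not told apart, so the orientation problem returns on the ring D side. Ring E would have to be put by copper chemistry on a phenol flanked on both sides. The plan also says nothing about rings A and B. The chosen plan sets against it a locked dioxin orientation and a ring E ether made by simple SNAr.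

**Alternative 2:** Quinone A4 is the hub. The ring E phenoxide and then dibenzofuranol A5 displace its two chlorides to give A3; reduction and a copper-mediated closure onto the bay bromide would finish the dioxin. This is the most convergent of the four plans and is shorter after fragment union than the chosen one: ring D arrives with its oxygens, and no Baeyer–Villiger step or benzyl removal is needed. Its weak points are the order and site of the two displacements on a quinone whose two chlorides are both activated, the ease with which aryloxy groups on quinones are exchanged, and the closure of a hydroquinone hydroxyl onto a bay bromide under copper and base, where the hydroquinone is easily oxidized. A5 also needs its own regiocontrolled dibenzofuran synthesis, which this plan does not supply. The chosen plan is longer at the end, but each aryl–oxygen bond forms at the only site available, and ring B is made together with its oxygens.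

**Alternative 3:** Ring B and the furan are made in one thermal step: the intramolecular Diels–Alder reaction of 2-aryloxyfuran A7 with its alkynylboronate, followed by opening of the oxygen bridge, gives A6. A6 is born with boron at C1 and a free hydroxyl at C2. This differentiation of the two dioxin positions is better than the allyl/benzyl pair of the chosen plan, which costs steps 2, 9 and 16. The weak points are the substrate and the step. A7 is an electron-rich, hydrolytically labile 2-aryloxy-4-methoxyfuran. The tether has only two atoms, so the cycloaddition must close a strained five-membered ring onto an oxanorbornadiene, and alkynylboronates are modest dienophiles. On this substrate class the step would be a new method. The chosen key step is a known cascade run on robust, isolable intermediates.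

Key step: step 7

Assumptions: the identifier is taken to mean the achiral structure of the SMILES string. Compounds 1, 7, 15 and 18 are taken as purchased. Compounds 10 and 11 are racemic; their single stereocentre is destroyed in step 7.

## Route

Step 1
Reactants: 1 2,3-dihydroxy-4-methoxybenzaldehyde
Product: 2 3-(benzyloxy)-2-hydroxy-4-methoxybenzaldehyde
Conditions: NaH (2.1 equiv), THF/DMSO, 0 °C to rt; BnBr (1.0 equiv)
Reagents that add atoms: benzyl bromide, BrCc1ccccc1
Why: Williamson alkylation of the dianion; the C3 phenoxide is not conjugated to the formyl group and is the more nucleophilic oxygen, while the C2 phenoxide is a chelated vinylogous carboxylate and stays free.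

Step 2
Reactants: 2 3-(benzyloxy)-2-hydroxy-4-methoxybenzaldehyde
Product: 3 2-(allyloxy)-3-(benzyloxy)-4-methoxybenzaldehyde
Conditions: allyl bromide, K2CO3, DMF, 50 °C
Reagents that add atoms: allyl bromide, C=CCBr
Why: Williamson etherification of the remaining hydrogen-bonded phenol; the two catechol oxygens now carry groups that can be removed independently.

Step 3
Reactants: 3 2-(allyloxy)-3-(benzyloxy)-4-methoxybenzaldehyde
Product: 5 2-(allyloxy)-3-(benzyloxy)-4-methoxyphenol, via aryl formate 4 (not isolated)
Conditions: mCPBA (1.2 equiv), CH2Cl2, 0 °C to rt; then K2CO3, MeOH, rt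
Reagents that add atoms: 3-chloroperoxybenzoic acid (mCPBA), OOC(=O)c1cccc(Cl)c1
Why: Baeyer–Villiger oxidation of an aldehyde whose ring has ortho and para alkoxy donors, so the aryl group migrates; the terminal alkene of the allyl ether should react with the peracid more slowly than the aldehyde, and the formate is cleaved by methanolysis.

Step 4
Reactants: 5 2-(allyloxy)-3-(benzyloxy)-4-methoxyphenol
Product: 6 2-(allyloxy)-3-(benzyloxy)-4,4-dimethoxycyclohexa-2,5-dien-1-one
Conditions: PhI(OAc)2, MeOH, 0 °C
Reagents that add atoms: methanol, CO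
Why: Oxidative dearomatization of a para-methoxyphenol by trivalent iodine in methanol to the quinone monoketal; the carbonyl stands at the former phenol carbon, next to the allyloxy carbon.

Step 5
Reactants: 7 phloroglucinol (benzene-1,3,5-triol)
Product: 8 1,3,5-tris(methoxymethoxy)benzene
Conditions: NaH, MOMCl, DMF, 0 °C to rt
Reagents that add atoms: chloromethyl methyl ether, COCCl
Why: Threefold O-alkylation of the phenoxide with a hard oxocarbenium-type electrophile; the acetal groups later direct lithiation and are removable by acid.

Step 6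
Reactants: 8 1,3,5-tris(methoxymethoxy)benzene; 6 2-(allyloxy)-3-(benzyloxy)-4,4-dimethoxycyclohexa-2,5-dien-1-one
Product: 10 racemic 2-(allyloxy)-3-(benzyloxy)-4,4-dimethoxy-1-[2,4,6-tris(methoxymethoxy)phenyl]cyclohexa-2,5-dien-1-ol, via aryllithium 9 (not isolated)
Conditions: n-BuLi, THF, 0 °C; then 6, THF, −78 °C; aq. NH4Cl
Reagents that add atoms: none
Why: Directed ortho-metalation between two acetal oxygens (all three ring positions are equivalent), then 1,2-addition of the aryllithium to the dienone carbonyl of the quinone monoketal at low temperature; the new stereocentre forms as a racemate and is removed in step 7.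

Step 7
Reactants: 10 racemic 2-(allyloxy)-3-(benzyloxy)-4,4-dimethoxy-1-[2,4,6-tris(methoxymethoxy)phenyl]cyclohexa-2,5-dien-1-ol
Product: 12 1-(allyloxy)-2-(benzyloxy)dibenzo[b,d]furan-3,7,9-triol, via para-quinol 11 (not isolated)
Conditions: 1 M aq. HCl, THF, 0 °C; then TsOH·H2O, allyl alcohol, 40 °C
Reagents that add atoms: water, O
Why: Cold dilute acid first hydrolyses the dimethyl ketal, whose oxocarbenium ion is stabilized directly by the second methoxy group and so forms faster than the tertiary carbinol can ionize toward a Stork–Danheiser-type transposition; in para-quinol 11 that carbinol can no longer ionize. TsOH in allyl alcohol then removes the three methoxymethyl groups by transacetalization, a freed ortho-phenol adds to the unsubstituted enone β-carbon, the tertiary benzylic hydroxyl leaves with the neighbouring hydrogen to form the furan double bond, and the remaining cyclohexenone enolizes to the C3 phenol. The closest known reaction type is the acid-mediated conversion of 4-(2-hydroxyaryl)-4-hydroxycyclohexadienones from quinone monoketals into dibenzofuranols. The furan closes by 5-exo-trig oxa-Michael addition; ring B is not closed but aromatized. No stereocentre is formed, and the one in 10 and 11 disappears. The step needs addition at the C–H β-carbon: the other β-carbon is a vinylogous ester carbon deactivated and shielded by its allyloxy group, and only addition at C–H can be followed by irreversible aromatization. Allyl alcohol as solvent makes any acid-catalysed alkoxy exchange at that vinylogous ester carbon degenerate and captures the methoxymethyl cations before they reach the nucleophilic ring A. The 1,2-aryl shift needs stronger acid than the intramolecular addition, and both ortho-oxygens of the symmetric aryl group give the same product.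

Step 8
Reactants: 12 1-(allyloxy)-2-(benzyloxy)dibenzo[b,d]furan-3,7,9-triol
Product: 13 1-(allyloxy)-2-(benzyloxy)-3,7,9-trimethoxydibenzo[b,d]furan
Conditions: Me2SO4, K2CO3, acetone, reflux
Reagents that add atoms: dimethyl sulfate, COS(=O)(=O)OC
Why: Williamson methylation of three phenols; the hard sulfate electrophile favours O- over C-methylation of the resorcinol-type ring A.

Step 9
Reactants: 13 1-(allyloxy)-2-(benzyloxy)-3,7,9-trimethoxydibenzo[b,d]furan
Product: 14 2-(benzyloxy)-3,7,9-trimethoxydibenzo[b,d]furan-1-ol
Conditions: Pd(PPh3)4 (cat.), morpholine, THF, rt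
Reagents that add atoms: none
Why: Tsuji–Trost-type deallylation: zerovalent palladium ionizes the allyl aryl ether and morpholine captures the allyl group; benzyl and methyl ethers are inert, so only the bay hydroxyl at C1 is set free.

Step 10
Reactants: 15 5-bromo-2,4-difluorobenzaldehyde
Product: 16 4,6-difluoroisophthalaldehyde (4,6-difluorobenzene-1,3-dicarbaldehyde)
Conditions: Pd(OAc)2 (cat.), PAd2(n-Bu), CO/H2 (1:1, 5 bar), TMEDA, toluene, 100 °C
Reagents that add atoms: carbon monoxide, [C-]#[O+]
Why: Palladium-catalysed reductive carbonylation (formylation) of an electron-poor aryl bromide with synthesis gas; the existing aldehyde and the aryl fluorides are not expected to react with the tertiary amine base.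

Step 11
Reactants: 16 4,6-difluoroisophthalaldehyde
Product: 17 5-bromo-4,6-difluoroisophthalaldehyde
Conditions: NBS, conc. H2SO4, 60 °C
Reagents that add atoms: N-bromosuccinimide, O=C1CCC(=O)N1Br
Why: Electrophilic bromination of a deactivated arene by protonated NBS; the carbon between the fluorines is ortho to both fluorines and meta to both formyl groups, whereas the only other free carbon lies between the two formyl groups.

Step 12
Reactants: 17 5-bromo-4,6-difluoroisophthalaldehyde; 18 3,5-dimethoxyphenol
Product: 19 5-bromo-4-(3,5-dimethoxyphenoxy)-6-fluoroisophthalaldehyde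
Conditions: 17 (2 equiv), K2CO3, MeCN, 0 °C to rt
Reagents that add atoms: none
Why: SNAr at one of two equivalent fluorines, each ortho to one formyl group and para to the other; excess 17 and the donor effect of the first aryloxy group on both formyl groups should hold the reaction at one substitution.

Step 13
Reactants: 14 2-(benzyloxy)-3,7,9-trimethoxydibenzo[b,d]furan-1-ol; 19 5-bromo-4-(3,5-dimethoxyphenoxy)-6-fluoroisophthalaldehyde
Product: 20 4-{[2-(benzyloxy)-3,7,9-trimethoxydibenzo[b,d]furan-1-yl]oxy}-5-bromo-6-(3,5-dimethoxyphenoxy)isophthalaldehyde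
Conditions: Cs2CO3, DMF, rt to 40 °C
Reagents that add atoms: none
Why: SNAr of the C1 phenoxide at the only remaining fluoride, which is activated by an ortho and a para formyl group; the C2 oxygen is benzylated, so no Smiles migration can occur and the first dioxin bond is placed unambiguously.

Step 14
Reactants: 20 4-{[2-(benzyloxy)-3,7,9-trimethoxydibenzo[b,d]furan-1-yl]oxy}-5-bromo-6-(3,5-dimethoxyphenoxy)isophthalaldehyde
Product: 22 4-{[2-(benzyloxy)-3,7,9-trimethoxydibenzo[b,d]furan-1-yl]oxy}-5-bromo-6-(3,5-dimethoxyphenoxy)benzene-1,3-diol, via bis-formate 21 (not isolated)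
Conditions: mCPBA (3 equiv), CH2Cl2, 0 °C to rt; then K2CO3, MeOH, rt
Reagents that add atoms: 3-chloroperoxybenzoic acid (mCPBA), OOC(=O)c1cccc(Cl)c1
Why: Twofold Baeyer–Villiger oxidation; each formyl group has an ortho and a para aryloxy donor, so aryl migration is expected, and the first formate makes the ring richer for the second oxidation; methanolysis frees the two ring D phenols.

Step 15
Reactants: 22 4-{[2-(benzyloxy)-3,7,9-trimethoxydibenzo[b,d]furan-1-yl]oxy}-5-bromo-6-(3,5-dimethoxyphenoxy)benzene-1,3-diol
Product: 23 2-(benzyloxy)-1-[2-bromo-3-(3,5-dimethoxyphenoxy)-4,6-dimethoxyphenoxy]-3,7,9-trimethoxydibenzo[b,d]furan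
Conditions: MeI, K2CO3, DMF, rt
Reagents that add atoms: iodomethane, CI
Why: Williamson methylation of the two phenols; ring D now carries only donors and is inert to nucleophilic attack.

Step 16
Reactants: 23 2-(benzyloxy)-1-[2-bromo-3-(3,5-dimethoxyphenoxy)-4,6-dimethoxyphenoxy]-3,7,9-trimethoxydibenzo[b,d]furan
Product: 24 1-[2-bromo-3-(3,5-dimethoxyphenoxy)-4,6-dimethoxyphenoxy]-3,7,9-trimethoxydibenzo[b,d]furan-2-ol
Conditions: BCl3, pentamethylbenzene, CH2Cl2, −78 °C
Reagents that add atoms: none
Why: Lewis-acid debenzylation with pentamethylbenzene as cation scavenger; at −78 °C methyl ethers, diaryl ethers and the aryl bromide should be untouched, and hydrogenolysis is avoided because it would also remove the bromine.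

Step 17
Reactants: 24 1-[2-bromo-3-(3,5-dimethoxyphenoxy)-4,6-dimethoxyphenoxy]-3,7,9-trimethoxydibenzo[b,d]furan-2-ol
Product: 25 hepta-O-methyl ether of 26 (all seven hydroxyls of 26 as methoxy groups)
Conditions: CuI (20 mol%), N,N-dimethylglycine·HCl, Cs2CO3, 1,4-dioxane, 105 °C
Reagents that add atoms: none
Why: Intramolecular Ullmann etherification under monovalent copper closes the six-membered dioxin; the C2 phenoxide can reach only the bromine-bearing carbon, and because ring D is electron-rich no Smiles migration can alter the orientation.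

Step 18
Reactants: 25 hepta-O-methyl ether of 26
Product: 26 CNP0256302.0: dibenzo[b,d]furan-3,7,9-triol whose C1 and C2 oxygens close a 1,4-dioxin onto ring D; ring D carries, counted from the carbon on the C2 oxygen, a 3,5-dihydroxyphenoxy group, OH, H and OH
Conditions: BBr3 (excess), CH2Cl2, −78 °C to rt; MeOH, then aqueous work-up under argon
Reagents that add atoms: none
Why: Lewis-acid cleavage of the seven aryl methyl ethers by BBr3; diaryl ethers, the dioxin and the furan are not cleaved by this reagent, and oxygen is excluded in the work-up because the free polyphenol is oxidizable.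

## Compound list

1 | 2,3-dihydroxy-4-methoxybenzaldehyde | O=Cc1ccc(OC)c(O)c1O | starting material
2 | 3-(benzyloxy)-2-hydroxy-4-methoxybenzaldehyde | O=Cc1ccc(OC)c(OCc2ccccc2)c1O | intermediate
3 | 2-(allyloxy)-3-(benzyloxy)-4-methoxybenzaldehyde | O=Cc1ccc(OC)c(OCc2ccccc2)c1OCC=C | intermediate
4 | 2-(allyloxy)-3-(benzyloxy)-4-methoxyphenyl formate (not isolated) | O=COc1ccc(OC)c(OCc2ccccc2)c1OCC=C | intermediate
5 | 2-(allyloxy)-3-(benzyloxy)-4-methoxyphenol | Oc1ccc(OC)c(OCc2ccccc2)c1OCC=C | intermediate
6 | 2-(allyloxy)-3-(benzyloxy)-4,4-dimethoxycyclohexa-2,5-dien-1-one | O=C1C=CC(OC)(OC)C(OCc2ccccc2)=C1OCC=C | intermediate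
7 | phloroglucinol (benzene-1,3,5-triol) | Oc1cc(O)cc(O)c1 | starting material
8 | 1,3,5-tris(methoxymethoxy)benzene | COCOc1cc(OCOC)cc(OCOC)c1 | intermediate
9 | 2,4,6-tris(methoxymethoxy)phenyllithium (not isolated) | [Li]c1c(OCOC)cc(OCOC)cc1OCOC | intermediate
10 | racemic 2-(allyloxy)-3-(benzyloxy)-4,4-dimethoxy-1-[2,4,6-tris(methoxymethoxy)phenyl]cyclohexa-2,5-dien-1-ol | COCOc1cc(OCOC)cc(OCOC)c1C1(O)C=CC(OC)(OC)C(OCc2ccccc2)=C1OCC=C | intermediate
11 | racemic 3-(allyloxy)-2-(benzyloxy)-4-hydroxy-4-[2,4,6-tris(methoxymethoxy)phenyl]cyclohexa-2,5-dien-1-one (not isolated) | COCOc1cc(OCOC)cc(OCOC)c1C1(O)C=CC(=O)C(OCc2ccccc2)=C1OCC=C | intermediate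
12 | 1-(allyloxy)-2-(benzyloxy)dibenzo[b,d]furan-3,7,9-triol | Oc1cc2oc3cc(O)cc(O)c3c2c(OCC=C)c1OCc1ccccc1 | intermediate
13 | 1-(allyloxy)-2-(benzyloxy)-3,7,9-trimethoxydibenzo[b,d]furan | COc1cc2oc3cc(OC)cc(OC)c3c2c(OCC=C)c1OCc1ccccc1 | intermediate
14 | 2-(benzyloxy)-3,7,9-trimethoxydibenzo[b,d]furan-1-ol | COc1cc2oc3cc(OC)cc(OC)c3c2c(O)c1OCc1ccccc1 | intermediate
15 | 5-bromo-2,4-difluorobenzaldehyde | O=Cc1cc(Br)c(F)cc1F | starting material
16 | 4,6-difluoroisophthalaldehyde | O=Cc1cc(C=O)c(F)cc1F | intermediate
17 | 5-bromo-4,6-difluoroisophthalaldehyde | O=Cc1cc(C=O)c(F)c(Br)c1F | intermediate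
18 | 3,5-dimethoxyphenol | COc1cc(O)cc(OC)c1 | starting material
19 | 5-bromo-4-(3,5-dimethoxyphenoxy)-6-fluoroisophthalaldehyde | O=Cc1cc(C=O)c(Oc2cc(OC)cc(OC)c2)c(Br)c1F | intermediate
20 | 4-{[2-(benzyloxy)-3,7,9-trimethoxydibenzo[b,d]furan-1-yl]oxy}-5-bromo-6-(3,5-dimethoxyphenoxy)isophthalaldehyde | O=Cc1cc(C=O)c(Oc2cc(OC)cc(OC)c2)c(Br)c1Oc1c(OCc2ccccc2)c(OC)cc2oc3cc(OC)cc(OC)c3c12 | intermediate
21 | 4-{[2-(benzyloxy)-3,7,9-trimethoxydibenzo[b,d]furan-1-yl]oxy}-5-bromo-6-(3,5-dimethoxyphenoxy)-1,3-phenylene diformate (not isolated) | O=COc1cc(OC=O)c(Oc2cc(OC)cc(OC)c2)c(Br)c1Oc1c(OCc2ccccc2)c(OC)cc2oc3cc(OC)cc(OC)c3c12 | intermediate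
22 | 4-{[2-(benzyloxy)-3,7,9-trimethoxydibenzo[b,d]furan-1-yl]oxy}-5-bromo-6-(3,5-dimethoxyphenoxy)benzene-1,3-diol | Oc1cc(O)c(Oc2cc(OC)cc(OC)c2)c(Br)c1Oc1c(OCc2ccccc2)c(OC)cc2oc3cc(OC)cc(OC)c3c12 | intermediate
23 | 2-(benzyloxy)-1-[2-bromo-3-(3,5-dimethoxyphenoxy)-4,6-dimethoxyphenoxy]-3,7,9-trimethoxydibenzo[b,d]furan | COc1cc(OC)c(Oc2cc(OC)cc(OC)c2)c(Br)c1Oc1c(OCc2ccccc2)c(OC)cc2oc3cc(OC)cc(OC)c3c12 | intermediate
24 | 1-[2-bromo-3-(3,5-dimethoxyphenoxy)-4,6-dimethoxyphenoxy]-3,7,9-trimethoxydibenzo[b,d]furan-2-ol | COc1cc(OC)c(Oc2cc(OC)cc(OC)c2)c(Br)c1Oc1c(O)c(OC)cc2oc3cc(OC)cc(OC)c3c12 | intermediate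
25 | hepta-O-methyl ether of 26 | COc1cc(OC)cc(Oc2c(OC)cc(OC)c3c2Oc2c(OC)cc4oc5cc(OC)cc(OC)c5c4c2O3)c1 | intermediate
26 | CNP0256302.0 (no stereocentre) | Oc1cc(O)cc(Oc2c(O)cc(O)c3c2Oc2c(O)cc4oc5cc(O)cc(O)c5c4c2O3)c1 | target

## Step count and least certain steps

Total: 18 steps. Longest linear sequence: 14 steps (1, 2, 3, 4, 6, 7, 8, 9, 13, 14, 15, 16, 17, 18, starting from compound 1). Side branches: step 5 (one step) and steps 10 to 12 (three steps).

**Step 7 (key step).** The most likely failure is a mismatch of rates. If removal of the methoxymethyl groups is slow, para-quinol 11 sits in acid without a free phenol. Hydrolytic loss of the allyl group at the vinylogous ester carbon, phenol addition at the allyloxy-bearing β-carbon, or a 1,2-aryl shift can then overtake the oxa-Michael closure. The fallback sets out from 6 and brings the ring A oxygen in unprotected, so that only the very labile ketal has to be hydrolysed. Compound 18 is brominated with NBS to 2-bromo-3,5-dimethoxyphenol F1, which is separated from its 4-bromo isomer. F1 is converted with two equivalents of n-BuLi at −78 °C into lithium 2-lithio-3,5-dimethoxyphenoxide F2. F2 adds to 6 to give racemic 2-(allyloxy)-3-(benzyloxy)-1-(2-hydroxy-4,6-dimethoxyphenyl)-4,4-dimethoxycyclohexa-2,5-dien-1-ol F3. Dilute aqueous oxalic acid in THF at 0 °C to rt should then trigger ketal hydrolysis and the same cascade at once, giving 1-(allyloxy)-2-(benzyloxy)-7,9-dimethoxydibenzo[b,d]furan-3-ol F4. Methylation of F4 with Me2SO4 and K2CO3 comes back to the route at 13.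

**Step 13.** Attack of the bay phenoxide of 14, which has substituents on both ortho positions, on a fluoride flanked by bromine and formyl may be slow. Displacement of the ring E aryloxy group at the other doubly activated carbon could then compete. The fallback reverses the order of assembly. It sets out from 14 and the smaller, symmetric difluoride 17 (in excess), which should give 4-{[2-(benzyloxy)-3,7,9-trimethoxydibenzo[b,d]furan-1-yl]oxy}-5-bromo-6-fluoroisophthalaldehyde F5. The remaining fluoride is then displaced by an excess of 18 with K2CO3 in MeCN, coming back at 20.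

**Step 14.** In the first Baeyer–Villiger oxidation the ring still carries a second formyl group and a bromine. Hydride migration in place of aryl migration (giving a benzoic acid) is therefore possible, and the peracid may also attack the electron-rich rings A and E. The fallback sets out from 14 and uses a ring D building block with one formyl group and one methoxy group already in place. Purchased 2-fluoro-4-hydroxy-5-methoxybenzaldehyde is brominated ortho to the hydroxyl (Br2, AcOH) to 3-bromo-2-fluoro-4-hydroxy-5-methoxybenzaldehyde F6. F6 is arylated by Chan–Lam coupling with (3,5-dimethoxyphenyl)boronic acid (Cu(OAc)2, pyridine, air) to 3-bromo-4-(3,5-dimethoxyphenoxy)-2-fluoro-5-methoxybenzaldehyde F7. SNAr of 14 on F7 (Cs2CO3, DMF, 100 °C) gives 2-{[2-(benzyloxy)-3,7,9-trimethoxydibenzo[b,d]furan-1-yl]oxy}-3-bromo-4-(3,5-dimethoxyphenoxy)-5-methoxybenzaldehyde F8. A single Baeyer–Villiger oxidation on this richer ring leads through 2-{[2-(benzyloxy)-3,7,9-trimethoxydibenzo[b,d]furan-1-yl]oxy}-3-bromo-4-(3,5-dimethoxyphenoxy)-5-methoxyphenyl formate F9 to 2-{[2-(benzyloxy)-3,7,9-trimethoxydibenzo[b,d]furan-1-yl]oxy}-3-bromo-4-(3,5-dimethoxyphenoxy)-5-methoxyphenol F10. Methylation of F10 with MeI comes back at 23. The price is a less activated SNAr step.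

**Step 17.** Oxidative addition of copper into a bromide flanked by two aryloxy groups on an electron-rich ring may be slow, and protodebromination would then dominate. The fallback sets out from 23 and turns the bromide into the nucleophilic partner of an oxidative coupling. Bromine–lithium exchange with n-BuLi at −78 °C gives {2-{[2-(benzyloxy)-3,7,9-trimethoxydibenzo[b,d]furan-1-yl]oxy}-6-(3,5-dimethoxyphenoxy)-3,5-dimethoxyphenyl}lithium F11. B(OMe)3 and acidic work-up give {2-{[2-(benzyloxy)-3,7,9-trimethoxydibenzo[b,d]furan-1-yl]oxy}-6-(3,5-dimethoxyphenoxy)-3,5-dimethoxyphenyl}boronic acid F12. Hydrogenolysis over Pd/C, now possible because no bromide is left, gives {6-(3,5-dimethoxyphenoxy)-2-[(2-hydroxy-3,7,9-trimethoxydibenzo[b,d]furan-1-yl)oxy]-3,5-dimethoxyphenyl}boronic acid F13. Intramolecular Chan–Lam coupling (Cu(OAc)2, pyridine, air, CH2Cl2, rt) comes back at 25.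

Further compounds
F1 | step 7 | 2-bromo-3,5-dimethoxyphenol | Oc1cc(OC)cc(OC)c1Br
F2 | step 7 | lithium 2-lithio-3,5-dimethoxyphenoxide | [Li]Oc1cc(OC)cc(OC)c1[Li]
F3 | step 7 | racemic 2-(allyloxy)-3-(benzyloxy)-1-(2-hydroxy-4,6-dimethoxyphenyl)-4,4-dimethoxycyclohexa-2,5-dien-1-ol | Oc1cc(OC)cc(OC)c1C1(O)C=CC(OC)(OC)C(OCc2ccccc2)=C1OCC=C
F4 | step 7 | 1-(allyloxy)-2-(benzyloxy)-7,9-dimethoxydibenzo[b,d]furan-3-ol | Oc1cc2oc3cc(OC)cc(OC)c3c2c(OCC=C)c1OCc1ccccc1
F5 | step 13 | 4-{[2-(benzyloxy)-3,7,9-trimethoxydibenzo[b,d]furan-1-yl]oxy}-5-bromo-6-fluoroisophthalaldehyde | O=Cc1cc(C=O)c(F)c(Br)c1Oc1c(OCc2ccccc2)c(OC)cc2oc3cc(OC)cc(OC)c3c12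
F6 | step 14 | 3-bromo-2-fluoro-4-hydroxy-5-methoxybenzaldehyde | O=Cc1cc(OC)c(O)c(Br)c1F
F7 | step 14 | 3-bromo-4-(3,5-dimethoxyphenoxy)-2-fluoro-5-methoxybenzaldehyde | O=Cc1cc(OC)c(Oc2cc(OC)cc(OC)c2)c(Br)c1F
F8 | step 14 | 2-{[2-(benzyloxy)-3,7,9-trimethoxydibenzo[b,d]furan-1-yl]oxy}-3-bromo-4-(3,5-dimethoxyphenoxy)-5-methoxybenzaldehyde | O=Cc1cc(OC)c(Oc2cc(OC)cc(OC)c2)c(Br)c1Oc1c(OCc2ccccc2)c(OC)cc2oc3cc(OC)cc(OC)c3c12
F9 | step 14 | 2-{[2-(benzyloxy)-3,7,9-trimethoxydibenzo[b,d]furan-1-yl]oxy}-3-bromo-4-(3,5-dimethoxyphenoxy)-5-methoxyphenyl formate | O=COc1cc(OC)c(Oc2cc(OC)cc(OC)c2)c(Br)c1Oc1c(OCc2ccccc2)c(OC)cc2oc3cc(OC)cc(OC)c3c12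
F10 | step 14 | 2-{[2-(benzyloxy)-3,7,9-trimethoxydibenzo[b,d]furan-1-yl]oxy}-3-bromo-4-(3,5-dimethoxyphenoxy)-5-methoxyphenol | Oc1cc(OC)c(Oc2cc(OC)cc(OC)c2)c(Br)c1Oc1c(OCc2ccccc2)c(OC)cc2oc3cc(OC)cc(OC)c3c12
F11 | step 17 | {2-{[2-(benzyloxy)-3,7,9-trimethoxydibenzo[b,d]furan-1-yl]oxy}-6-(3,5-dimethoxyphenoxy)-3,5-dimethoxyphenyl}lithium | COc1cc(OC)c(Oc2cc(OC)cc(OC)c2)c([Li])c1Oc1c(OCc2ccccc2)c(OC)cc2oc3cc(OC)cc(OC)c3c12
F12 | step 17 | {2-{[2-(benzyloxy)-3,7,9-trimethoxydibenzo[b,d]furan-1-yl]oxy}-6-(3,5-dimethoxyphenoxy)-3,5-dimethoxyphenyl}boronic acid | COc1cc(OC)c(Oc2cc(OC)cc(OC)c2)c(B(O)O)c1Oc1c(OCc2ccccc2)c(OC)cc2oc3cc(OC)cc(OC)c3c12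
F13 | step 17 | {6-(3,5-dimethoxyphenoxy)-2-[(2-hydroxy-3,7,9-trimethoxydibenzo[b,d]furan-1-yl)oxy]-3,5-dimethoxyphenyl}boronic acid | COc1cc(OC)c(Oc2cc(OC)cc(OC)c2)c(B(O)O)c1Oc1c(O)c(OC)cc2oc3cc(OC)cc(OC)c3c12
A1 | alternative 1 | 4-(tert-butyldimethylsilyloxy)-5-ethoxy-2,3-diisopropoxyphenol | CCOc1cc(O)c(OC(C)C)c(OC(C)C)c1O[Si](C)(C)C(C)(C)C
A2 | alternative 1 | 4-(tert-butyldimethylsilyloxy)-4-(1-ethoxyvinyl)-2,3-diisopropoxycyclobut-2-en-1-one | CCOC(=C)C1(O[Si](C)(C)C(C)(C)C)C(=O)C(OC(C)C)=C1OC(C)C
A3 | alternative 2 | 2-(3,5-dimethoxyphenoxy)-3-[(1-bromo-3,7,9-trimethoxydibenzofuran-2-yl)oxy]-5-methoxy-1,4-benzoquinone | COC1=CC(=O)C(Oc2cc(OC)cc(OC)c2)=C(Oc2c(OC)cc3oc4cc(OC)cc(OC)c4c3c2Br)C1=O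
A4 | alternative 2 | 2,3-dichloro-5-methoxy-1,4-benzoquinone | COC1=CC(=O)C(Cl)=C(Cl)C1=O
A5 | alternative 2 | 1-bromo-3,7,9-trimethoxydibenzofuran-2-ol | COc1cc2oc3cc(OC)cc(OC)c3c2c(Br)c1O
A6 | alternative 3 | 3,7,9-trimethoxy-1-(pinacolboryl)dibenzofuran-2-ol | COc1cc2oc3cc(OC)cc(OC)c3c2c(B2OC(C)(C)C(C)(C)O2)c1O
A7 | alternative 3 | 2-{3,5-dimethoxy-2-[(pinacolboryl)ethynyl]phenoxy}-4-methoxyfuran | COc1coc(Oc2cc(OC)cc(OC)c2C#CB2OC(C)(C)C(C)(C)O2)c1
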